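(Readings and results stem from a simulated flask on assumed constants; the scatter is artificial.)

Watch the target. The dawn run is the flask asked about, followed up to 4.00 min.

| flask | substrate | gas | remark | time |
|---|---|---|---|---|
| dawn | 0.050 M | 28 mM (held) | the very flask that is asked about, followed so far |  |
| flask | 0.050 M | 28 mM (held) |  | 8.0 min |

- dawn (time / min: isomer of the product / %, target / %): 0.250: 0, 2.7; 0.833: 3.3, 15.4; 1.33: 8.5, 20.8; 2.00: 15.8, 20.4; 3.00: 25.4, 14.0; 4.00: 30.3, 7.3

(each reading ± 0.3 percentage points)

- share of isomer of the product in isomer of the product plus target at 20 s
- share of isomer of the product in isomer of the product plus target at 80 s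
- share of isomer of the product in isomer of the product plus target at 8.0 min
- which of isomer of the product and target there is more of at 8.0 min

- at the start none of the gas is in solution

Between the last two readings, [target] falls from 14.0% to 7.3%, at 0.651 min⁻¹. Call this the fade rate, the pseudo-first-order rate of fall of [target] between two late readings.

Two chemists argue over the last question. The first says [target] simply goes on fading. So 7.3% becomes 0.540% at 8.0 min. With [isomer of the product] held at 30.3%, his share is 98.3%.

The second chemist takes his held [isomer of the product] and goes round once more. Between 1.33 min and 2.00 min, [isomer of the product] gains 0.529 min⁻¹ per unit of [target]. Over the last interval it gains 4.90 % min⁻¹, less than the 5.63 % min⁻¹ that gain predicts. So she lets some return, at 0.0263 min⁻¹, a rough reading, since that gap is small beside the scatter of 0.3 percentage points on each reading. That return against the fade rate puts a floor of 1.22% under [target], higher than his figure. Her share is 96.1%.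

The forecast stands with the first chemist: 7%, 29%, 98%, and isomer of the product ahead, for “the isomer clearly leads”.

The simulation gives 5.95%, 29.3% and 97.9%, with isomer of the product ahead, 30.6% against 0.667%.

    substrate ⇌ intermediate A (K = 0.140, k = 0.230 s⁻¹)
    coupling partner + intermediate A → intermediate B (k = 7.10 M⁻¹ s⁻¹)
    intermediate B ⇌ target (K = 2.00, k = 0.160 s⁻¹)
    target ⇌ isomer of the product (K = 15.0, k = 0.00960 s⁻¹)
    coupling partner + target → over-reaction product (k = 0.940 M⁻¹ s⁻¹)
    gas ⇌ coupling partner, rate k6*(csat - [coupling partner]) (kL = 0.0370 s⁻¹)

The first chemist wins: this flask's [target] stands under her floor. From 7.18% at 4.00 min it falls at a mean 0.594 min⁻¹, against the fade rate of 0.651 min⁻¹. Over-reaction product reaches 68.4% at 8.00 min. The neighbour flask with 0.20 M of substrate ends on the second chemist's side, with a share of 92.1%, under her 96.1%. Its [target] is 3.81% of its own charge, which at the fade rate lies 2.68 min of fading behind this flask's 0.667%.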